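**Plan**

1. Numbering used throughout (labdane): ring A = C1–C5 + C10, ring B = C5–C10, C17 on C8, C11–C12 between C9 and the butenolide (C13–C16), C18 (α) and C19 (β) on C4, C20 on C10; β is the face of C20.
2. Cuts: C12–C13 (the lactone is joined as a bought, preformed ring), C4–C18, then C5–C10 together with C3–C4 (intramolecular Diels–Alder reaction of an acyclic trienal), then C8–C9 (Ireland–Claisen rearrangement) and C10–C20/C1–C2 (alkyne carbometalation–coupling).
3. Feature that allows the key event: C1, C2 and C3 of ring A are plain CH2 groups and C4 bears the C19 carbonyl carbon. So C10=C1–C2=C3 can be a diene, C4=C5–C19HO its enal dienophile, and the ring-B carbons C6–C9 (already carrying C17 and C11=C12) the four-atom tether.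
4. Forward order: acyclic C8–C9 unit, then diene, then trienal; one cycloaddition closes ring B (C5–C10 bond) and, with the C3–C4 bond, ring A last; after that no ring is formed.
5. Stereochemistry: C8 and C9 from the enantioselective boron-enolate Ireland–Claisen step; C5 and C10 from the endo, chair-like cycloaddition in which the C8 and C9 substituents sit equatorial; C4 from α-face methylation anti to C20.

Key step: step 12

Assumption: the sense of induction of the (R,R)-configured boron controller in step 5 is taken, by analogy with simple (E)-allyl esters, to give the (2R,3S) acid; the (S,S)-controller, made the same way, would give the mirror-image series.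

**Route**

Step 1
Reactants: 1 3-(trimethylsilyl)prop-2-ynal; 2 triethyl phosphonoacetate
Product: 3 ethyl (2E)-5-(trimethylsilyl)pent-2-en-4-ynoate
Conditions: LiCl, DBU, MeCN, 0 °C to rt
Reagents that add atoms: none
Why: Horner–Wadsworth–Emmons olefination of the ynal with the lithium-chelated phosphonate anion under mild amine-base conditions should give the (E)-enoate and leave the C-silyl alkyne untouched.

Step 2
Reactants: 3 ethyl (2E)-5-(trimethylsilyl)pent-2-en-4-ynoate
Product: 4 (2E)-5-(trimethylsilyl)pent-2-en-4-yn-1-ol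
Conditions: iBu2AlH (2.2 equiv), CH2Cl2, −78 to 0 °C
Reagents that add atoms: none
Why: 1,2-reduction of the conjugated ester by the aluminium hydride should give the allylic alcohol without touching the enyne, whose (E) geometry is carried on.

Step 3
Reactants: 5 δ-valerolactone (oxan-2-one)
Product: 8 5-[(tert-butyldimethylsilyl)oxy]pentanoic acid, via sodium 5-hydroxypentanoate 6 (not isolated), via bis-silyl derivative 7 (not isolated)
Conditions: NaOH, H2O/MeOH, rt, then evaporation; TBSCl, imidazole, DMF, rt; K2CO3 (cat.), MeOH/THF/H2O, rt, then pH 4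
Reagents that add atoms: sodium hydroxide [Na+].[OH-]; tert-butyldimethylsilyl chloride CC(C)(C)[Si](C)(C)Cl
Why: saponification opens the lactone, silylation caps both oxygens and the labile silyl ester is then hydrolysed selectively (standard hydroxy-acid protection sequence), which leaves the primary silyl ether as the later C5 handle.

Step 4
Reactants: 8 5-[(tert-butyldimethylsilyl)oxy]pentanoic acid; 4 (2E)-5-(trimethylsilyl)pent-2-en-4-yn-1-ol
Product: 9 (2E)-5-(trimethylsilyl)pent-2-en-4-yn-1-yl 5-[(tert-butyldimethylsilyl)oxy]pentanoate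
Conditions: DCC, DMAP (cat.), CH2Cl2, 0 °C to rt
Reagents that add atoms: none
Why: Steglich esterification joins the acid (C5–C8, C17) and the enynol (C12, C11, C9, C10, C1) without disturbing the silyl groups.

Step 5
Reactants: 9 (2E)-5-(trimethylsilyl)pent-2-en-4-yn-1-yl 5-[(tert-butyldimethylsilyl)oxy]pentanoate
Product: 12 (2R,3S)-2-{3-[(tert-butyldimethylsilyl)oxy]propyl}-3-ethenyl-5-(trimethylsilyl)pent-4-ynoic acid, via boron ketene acetal 10 (not isolated), via boron carboxylate 11 (not isolated)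
Conditions: (1R,2R)-N,N'-bis{[3,5-bis(trifluoromethyl)phenyl]sulfonyl}-1,2-diphenylethane-1,2-diamine, BBr3, CH2Cl2, rt, then evacuation; 9, iPr2NEt, CH2Cl2, −78 °C, then −20 °C; aqueous work-up
Reagents that add atoms: none
Why: Ireland–Claisen rearrangement through a chiral boron enolate, in which the Z(O) ketene acetal 10 formed with iPr2NEt in CH2Cl2 and the (E)-allylic double bond react through a chair transition state to the syn acid, creating the C8–C9 bond and both stereocenters, while the C2-symmetric diazaborolidine selects the enolate face and so fixes the absolute configuration.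

Step 6
Reactants: 12 (2R,3S)-2-{3-[(tert-butyldimethylsilyl)oxy]propyl}-3-ethenyl-5-(trimethylsilyl)pent-4-ynoic acid
Product: 14 (2R,3S)-2-{3-[(tert-butyldimethylsilyl)oxy]propyl}-3-ethenylpent-4-yn-1-ol, via silylalkyne alcohol 13 (not isolated)
Conditions: LiAlH4, THF, 0 °C; aqueous work-up; then K2CO3 (cat.), MeOH, rt
Reagents that add atoms: none
Why: LiAlH4 reduces the carboxylic acid to the C17 primary alcohol and mild methanolysis then removes the alkynyl silyl group, neither operation affecting the non-acidic C8 and C9 stereocenters or the silyl ether.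

Step 7
Reactants: 14 (2R,3S)-2-{3-[(tert-butyldimethylsilyl)oxy]propyl}-3-ethenylpent-4-yn-1-ol
Product: 15 tert-butyl{[(2R,3S)-2-{3-[(tert-butyldimethylsilyl)oxy]propyl}-3-ethenylpent-4-yn-1-yl]oxy}diphenylsilane
Conditions: TBDPSCl, imidazole, DMF, rt
Reagents that add atoms: tert-butyl(chloro)diphenylsilane CC(C)(C)[Si](Cl)(c1ccccc1)c1ccccc1
Why: standard silylation protects the C17 hydroxyl as a robust silyl ether that survives the later selective removal of the primary TBS group.

Step 8
Reactants: 15 tert-butyl{[(2R,3S)-2-{3-[(tert-butyldimethylsilyl)oxy]propyl}-3-ethenylpent-4-yn-1-yl]oxy}diphenylsilane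
Product: 17 tert-butyl{[(2R,3S,4E)-2-{3-[(tert-butyldimethylsilyl)oxy]propyl}-3-ethenyl-4-methylhepta-4,6-dien-1-yl]oxy}diphenylsilane, via alkenylalane 16 (not isolated)
Conditions: AlMe3 (3 equiv), Cp2ZrCl2 (20 mol %), CH2Cl2, 0 °C to rt; then vinyl bromide, Pd(PPh3)4 (5 mol %), ZnCl2 (10 mol %), THF, rt
Reagents that add atoms: trimethylaluminium C[Al](C)C; vinyl bromide C=CBr
Why: zirconium-catalysed carboalumination of the terminal alkyne (syn addition, methyl to the internal carbon C10) followed by palladium-catalysed cross-coupling of the alkenylalane 16 with vinyl bromide under retention (Negishi coupling) should give the diene with the C9 tether trans and the methyl group cis to the new vinyl unit.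

Step 9
Reactants: 17 tert-butyl{[(2R,3S,4E)-2-{3-[(tert-butyldimethylsilyl)oxy]propyl}-3-ethenyl-4-methylhepta-4,6-dien-1-yl]oxy}diphenylsilane
Product: 18 (4R,5S,6E)-4-{[(tert-butyldiphenylsilyl)oxy]methyl}-5-ethenyl-6-methylnona-6,8-dien-1-ol
Conditions: PPTS (cat.), EtOH, 40 °C
Reagents that add atoms: none
Why: acid-catalysed ethanolysis cleaves the unhindered primary TBS ether much faster than the TBDPS ether, which frees only the C5 hydroxyl.

Step 10
Reactants: 18 (4R,5S,6E)-4-{[(tert-butyldiphenylsilyl)oxy]methyl}-5-ethenyl-6-methylnona-6,8-dien-1-ol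
Product: 19 (4R,5S,6E)-4-{[(tert-butyldiphenylsilyl)oxy]methyl}-5-ethenyl-6-methylnona-6,8-dienal
Conditions: Dess–Martin periodinane, CH2Cl2, 0 °C to rt
Reagents that add atoms: none
Why: Dess–Martin oxidation converts the primary alcohol into the aldehyde under near-neutral conditions that the skipped triene tolerates.

Step 11
Reactants: 19 (4R,5S,6E)-4-{[(tert-butyldiphenylsilyl)oxy]methyl}-5-ethenyl-6-methylnona-6,8-dienal; 20 (triphenylphosphoranylidene)acetaldehyde
Product: 21 (2E,6R,7S,8E)-6-{[(tert-butyldiphenylsilyl)oxy]methyl}-7-ethenyl-8-methylundeca-2,8,10-trienal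
Conditions: toluene, 80 °C
Reagents that add atoms: none
Why: Wittig olefination with the stabilised formyl ylide should give the (E)-enal, which installs C4 and C19 and completes the dienophile.

Step 12
Reactants: 21 (2E,6R,7S,8E)-6-{[(tert-butyldiphenylsilyl)oxy]methyl}-7-ethenyl-8-methylundeca-2,8,10-trienal
Product: 22 (1R,4aS,5S,6R,8aS)-6-{[(tert-butyldiphenylsilyl)oxy]methyl}-5-ethenyl-4a-methyl-1,2,4a,5,6,7,8,8a-octahydronaphthalene-1-carbaldehyde (trans-fused; 4α-CHO, 5α-H, 8α-CH2OSi, 9β-vinyl, 10β-methyl, C1=C2)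
Conditions: Me2AlCl (1.2 equiv), CH2Cl2, −78 to −20 °C
Reagents that add atoms: none
Why: Me2AlCl binds the formyl oxygen and the (E)-enal C4=C5 adds suprafacially to the s-cis diene C10=C1–C2=C3 in an intramolecular Diels–Alder reaction of the terminally activated 1,7,9-decatriene type, the closest precedent being Lewis-acid-promoted cycloadditions of (2E,8E)-deca-2,8,10-trienals to trans-fused octalins. The transition state is asynchronous: the bond from the enal β-carbon C5 to C10 is the more advanced one and closes ring B through the four-atom tether C6–C9 (fused mode, chair-like), and the C3–C4 bond then completes ring A as the cyclohexene of the [4+2] event, so that ring A is the last ring to close. C10 is set by the diene geometry (tether outside, methyl inside, hence an angular methyl group) and by the diene face that lets the C8 silyloxymethyl and C9 vinyl groups sit equatorial on the chair tether; C5 follows from the (E)-dienophile and the endo transition state with the aluminium-bound formyl group under the diene, which gives the trans ring fusion (5α-H, 10β-methyl); C4 (4α-CHO) is a by-product of the endo mode and is reset in step 13. The step needs endo over exo selectivity, secured by the Lewis acid and the low temperature, and diastereofacial selectivity, secured by the two tether substituents, since the other trans-fused transition state would place both of them axial. The inside methyl group twists the diene and slows the reaction, which the Lewis-acid activation of the enal is meant to offset.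

Step 13
Reactants: 22 (1R,4aS,5S,6R,8aS)-6-{[(tert-butyldiphenylsilyl)oxy]methyl}-5-ethenyl-4a-methyl-1,2,4a,5,6,7,8,8a-octahydronaphthalene-1-carbaldehyde
Product: 24 (1S,4aR,5S,6R,8aR)-6-{[(tert-butyldiphenylsilyl)oxy]methyl}-5-ethenyl-1,4a-dimethyl-1,2,4a,5,6,7,8,8a-octahydronaphthalene-1-carbaldehyde (4α-methyl, 4β-CHO), via potassium enolate 23 (not isolated)
Conditions: KOtBu, THF/tBuOH, 0 °C; MeI, 0 °C to rt
Reagents that add atoms: iodomethane CI
Why: C-methylation of the aldehyde enolate 23 should occur on the α face, anti to the axial 10β-methyl group that shields the β face in a 1,3-diaxial sense, so that C4 becomes quaternary with 4α-methyl and 4β-formyl (enolate alkylation under steric approach control).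

Step 14
Reactants: 24 (1S,4aR,5S,6R,8aR)-6-{[(tert-butyldiphenylsilyl)oxy]methyl}-5-ethenyl-1,4a-dimethyl-1,2,4a,5,6,7,8,8a-octahydronaphthalene-1-carbaldehyde
Product: 25 (1S,4aR,5S,6R,8aR)-6-{[(tert-butyldiphenylsilyl)oxy]methyl}-5-ethenyl-1,4a-dimethyl-1,2,4a,5,6,7,8,8a-octahydronaphthalene-1-carboxylic acid
Conditions: NaClO2, NaH2PO4, 2-methylbut-2-ene, tBuOH/H2O, rt
Reagents that add atoms: sodium chlorite [Na+].[O-]Cl=O
Why: Pinnick oxidation converts the hindered aldehyde into the C19 carboxylic acid while the alkene scavenger protects the two double bonds from hypochlorite.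

Step 15
Reactants: 26 furan-2(5H)-one
Product: 28 3-bromofuran-2(5H)-one, via dibromolactone 27 (not isolated)
Conditions: Br2, Et2O, 0 °C to rt; then Et3N, 0 °C
Reagents that add atoms: bromine BrBr
Why: bromine adds across the butenolide double bond and the amine then removes the acidic C3 proton with loss of the C4 bromide (bromination–dehydrobromination), which gives the α-bromo butenolide.

Step 16
Reactants: 25 (1S,4aR,5S,6R,8aR)-6-{[(tert-butyldiphenylsilyl)oxy]methyl}-5-ethenyl-1,4a-dimethyl-1,2,4a,5,6,7,8,8a-octahydronaphthalene-1-carboxylic acid; 28 3-bromofuran-2(5H)-one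
Product: 30 (1S,4aR,5S,6R,8aR)-6-{[(tert-butyldiphenylsilyl)oxy]methyl}-1,4a-dimethyl-5-[2-(2-oxo-2,5-dihydrofuran-3-yl)ethyl]-1,2,4a,5,6,7,8,8a-octahydronaphthalene-1-carboxylic acid, via bis-borane adduct 29 (not isolated)
Conditions: 9-BBN-H (2.5 equiv), THF, 0 °C to rt; then 28, PdCl2(dppf) (5 mol %), AsPh3 (10 mol %), Cs2CO3, DMF/H2O, rt; acidic work-up
Reagents that add atoms: none
Why: 9-BBN-H first masks the acid as an acyloxyborane and hydroborates only the monosubstituted C11=C12 alkene at its terminus, and the resulting primary alkylborane is joined to the α-bromo butenolide by a B-alkyl Suzuki–Miyaura coupling, which attaches the ready-made lactone ring through the C12–C13 bond.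

Step 17
Reactants: 30 (1S,4aR,5S,6R,8aR)-6-{[(tert-butyldiphenylsilyl)oxy]methyl}-1,4a-dimethyl-5-[2-(2-oxo-2,5-dihydrofuran-3-yl)ethyl]-1,2,4a,5,6,7,8,8a-octahydronaphthalene-1-carboxylic acid
Product: 31 (1S,4aR,5S,6R,8aR)-6-{[(tert-butyldiphenylsilyl)oxy]methyl}-1,4a-dimethyl-5-[2-(2-oxo-2,5-dihydrofuran-3-yl)ethyl]decahydronaphthalene-1-carboxylic acid
Conditions: H2 (3 atm), RhCl(PPh3)3 (10 mol %), benzene/EtOH, rt
Reagents that add atoms: none
Why: homogeneous hydrogenation with RhCl(PPh3)3 should reduce the cis-disubstituted ring-A alkene but not the trisubstituted, conjugated butenolide double bond (steric discrimination typical of this catalyst).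

Step 18
Reactants: 31 (1S,4aR,5S,6R,8aR)-6-{[(tert-butyldiphenylsilyl)oxy]methyl}-1,4a-dimethyl-5-[2-(2-oxo-2,5-dihydrofuran-3-yl)ethyl]decahydronaphthalene-1-carboxylic acid
Product: 32 (1S,4aR,5S,6R,8aR)-6-(hydroxymethyl)-1,4a-dimethyl-5-[2-(2-oxo-2,5-dihydrofuran-3-yl)ethyl]decahydronaphthalene-1-carboxylic acid (target)
Conditions: HF·pyridine, THF/pyridine, 0 °C to rt
Reagents that add atoms: none
Why: fluoride-mediated cleavage of the silyl ether under mildly acidic conditions frees the C17 hydroxyl without harming the butenolide or the acid and gives the target.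

**Compound list**

1 | 3-(trimethylsilyl)prop-2-ynal | C[Si](C)(C)C#CC=O | starting material
2 | triethyl phosphonoacetate | CCOC(=O)CP(=O)(OCC)OCC | starting material
3 | ethyl (2E)-5-(trimethylsilyl)pent-2-en-4-ynoate | CCOC(=O)/C=C/C#C[Si](C)(C)C | intermediate
4 | (2E)-5-(trimethylsilyl)pent-2-en-4-yn-1-ol | OC/C=C/C#C[Si](C)(C)C | intermediate
5 | δ-valerolactone (oxan-2-one) | O=C1CCCCO1 | starting material
6 | sodium 5-hydroxypentanoate | [Na+].[O-]C(=O)CCCCO | intermediate
7 | tert-butyldimethylsilyl 5-[(tert-butyldimethylsilyl)oxy]pentanoate | CC(C)(C)[Si](C)(C)OCCCCC(=O)O[Si](C)(C)C(C)(C)C | intermediate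
8 | 5-[(tert-butyldimethylsilyl)oxy]pentanoic acid | CC(C)(C)[Si](C)(C)OCCCCC(=O)O | intermediate
9 | (2E)-5-(trimethylsilyl)pent-2-en-4-yn-1-yl 5-[(tert-butyldimethylsilyl)oxy]pentanoate | CC(C)(C)[Si](C)(C)OCCCCC(=O)OC/C=C/C#C[Si](C)(C)C | intermediate
10 | boron ketene acetal of 9 (alkyl chain cis to O–B; boron in the (4R,5R)-1,3-bis{[3,5-bis(trifluoromethyl)phenyl]sulfonyl}-4,5-diphenyl-1,3,2-diazaborolidine) | CC(C)(C)[Si](C)(C)OCCC/C=C(/OC/C=C/C#C[Si](C)(C)C)OB1N(S(=O)(=O)c2cc(cc(c2)C(F)(F)F)C(F)(F)F)[C@H](c2ccccc2)[C@@H](c2ccccc2)N1S(=O)(=O)c1cc(cc(c1)C(F)(F)F)C(F)(F)F | intermediate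
11 | (4R,5R)-diazaborolidin-2-yl carboxylate of acid 12 | CC(C)(C)[Si](C)(C)OCCC[C@@H](C(=O)OB1N(S(=O)(=O)c2cc(cc(c2)C(F)(F)F)C(F)(F)F)[C@H](c2ccccc2)[C@@H](c2ccccc2)N1S(=O)(=O)c1cc(cc(c1)C(F)(F)F)C(F)(F)F)[C@H](C=C)C#C[Si](C)(C)C | intermediate
12 | (2R,3S)-2-{3-[(tert-butyldimethylsilyl)oxy]propyl}-3-ethenyl-5-(trimethylsilyl)pent-4-ynoic acid | CC(C)(C)[Si](C)(C)OCCC[C@@H](C(=O)O)[C@H](C=C)C#C[Si](C)(C)C | intermediate
13 | (2R,3S)-2-{3-[(tert-butyldimethylsilyl)oxy]propyl}-3-ethenyl-5-(trimethylsilyl)pent-4-yn-1-ol | CC(C)(C)[Si](C)(C)OCCC[C@@H](CO)[C@H](C=C)C#C[Si](C)(C)C | intermediate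
14 | (2R,3S)-2-{3-[(tert-butyldimethylsilyl)oxy]propyl}-3-ethenylpent-4-yn-1-ol | CC(C)(C)[Si](C)(C)OCCC[C@@H](CO)[C@H](C=C)C#C | intermediate
15 | tert-butyl{[(2R,3S)-2-{3-[(tert-butyldimethylsilyl)oxy]propyl}-3-ethenylpent-4-yn-1-yl]oxy}diphenylsilane | CC(C)(C)[Si](C)(C)OCCC[C@@H](CO[Si](c1ccccc1)(c1ccccc1)C(C)(C)C)[C@H](C=C)C#C | intermediate
16 | (E)-alkenyl(dimethyl)alane from 15 (methyl on C10, aluminium on C1, trans to C9) | CC(C)(C)[Si](C)(C)OCCC[C@@H](CO[Si](c1ccccc1)(c1ccccc1)C(C)(C)C)[C@H](C=C)/C(C)=C/[Al](C)C | intermediate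
17 | tert-butyl{[(2R,3S,4E)-2-{3-[(tert-butyldimethylsilyl)oxy]propyl}-3-ethenyl-4-methylhepta-4,6-dien-1-yl]oxy}diphenylsilane | CC(C)(C)[Si](C)(C)OCCC[C@@H](CO[Si](c1ccccc1)(c1ccccc1)C(C)(C)C)[C@H](C=C)/C(C)=C/C=C | intermediate
18 | (4R,5S,6E)-4-{[(tert-butyldiphenylsilyl)oxy]methyl}-5-ethenyl-6-methylnona-6,8-dien-1-ol | OCCC[C@@H](CO[Si](c1ccccc1)(c1ccccc1)C(C)(C)C)[C@H](C=C)/C(C)=C/C=C | intermediate
19 | (4R,5S,6E)-4-{[(tert-butyldiphenylsilyl)oxy]methyl}-5-ethenyl-6-methylnona-6,8-dienal | O=CCC[C@@H](CO[Si](c1ccccc1)(c1ccccc1)C(C)(C)C)[C@H](C=C)/C(C)=C/C=C | intermediate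
20 | (triphenylphosphoranylidene)acetaldehyde | O=CC=P(c1ccccc1)(c1ccccc1)c1ccccc1 | starting material
21 | (2E,6R,7S,8E)-6-{[(tert-butyldiphenylsilyl)oxy]methyl}-7-ethenyl-8-methylundeca-2,8,10-trienal | O=C/C=C/CC[C@@H](CO[Si](c1ccccc1)(c1ccccc1)C(C)(C)C)[C@H](C=C)/C(C)=C/C=C | intermediate
22 | (1R,4aS,5S,6R,8aS)-6-{[(tert-butyldiphenylsilyl)oxy]methyl}-5-ethenyl-4a-methyl-1,2,4a,5,6,7,8,8a-octahydronaphthalene-1-carbaldehyde | C[C@]12C=CC[C@@H](C=O)[C@@H]1CC[C@@H](CO[Si](c3ccccc3)(c3ccccc3)C(C)(C)C)[C@@H]2C=C | intermediate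
23 | potassium enolate of 22 (C4=C19–OK) | C[C@]12C=CCC(=C[O-])[C@@H]1CC[C@@H](CO[Si](c3ccccc3)(c3ccccc3)C(C)(C)C)[C@@H]2C=C.[K+] | intermediate
24 | (1S,4aR,5S,6R,8aR)-6-{[(tert-butyldiphenylsilyl)oxy]methyl}-5-ethenyl-1,4a-dimethyl-1,2,4a,5,6,7,8,8a-octahydronaphthalene-1-carbaldehyde | C[C@]12C=CC[C@](C)(C=O)[C@@H]1CC[C@@H](CO[Si](c3ccccc3)(c3ccccc3)C(C)(C)C)[C@@H]2C=C | intermediate
25 | (1S,4aR,5S,6R,8aR)-6-{[(tert-butyldiphenylsilyl)oxy]methyl}-5-ethenyl-1,4a-dimethyl-1,2,4a,5,6,7,8,8a-octahydronaphthalene-1-carboxylic acid | C[C@]12C=CC[C@](C)(C(=O)O)[C@@H]1CC[C@@H](CO[Si](c3ccccc3)(c3ccccc3)C(C)(C)C)[C@@H]2C=C | intermediate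
26 | furan-2(5H)-one | O=C1C=CCO1 | starting material
27 | trans-3,4-dibromodihydrofuran-2(3H)-one (racemic) | O=C1OC[C@H](Br)[C@H]1Br.O=C1OC[C@@H](Br)[C@@H]1Br | intermediate
28 | 3-bromofuran-2(5H)-one | O=C1OCC=C1Br | intermediate
29 | bis-borane adduct of 25 (9-BBN on C12, carboxyl group as 9-BBN acyloxyborane) | C[C@]12C=CC[C@](C)(C(=O)OB3C4CCCC3CCC4)[C@@H]1CC[C@@H](CO[Si](c5ccccc5)(c5ccccc5)C(C)(C)C)[C@@H]2CCB6C7CCCC6CCC7 | intermediate
30 | (1S,4aR,5S,6R,8aR)-6-{[(tert-butyldiphenylsilyl)oxy]methyl}-1,4a-dimethyl-5-[2-(2-oxo-2,5-dihydrofuran-3-yl)ethyl]-1,2,4a,5,6,7,8,8a-octahydronaphthalene-1-carboxylic acid | C[C@]12C=CC[C@](C)(C(=O)O)[C@@H]1CC[C@@H](CO[Si](c3ccccc3)(c3ccccc3)C(C)(C)C)[C@@H]2CCC1=CCOC1=O | intermediate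
31 | (1S,4aR,5S,6R,8aR)-6-{[(tert-butyldiphenylsilyl)oxy]methyl}-1,4a-dimethyl-5-[2-(2-oxo-2,5-dihydrofuran-3-yl)ethyl]decahydronaphthalene-1-carboxylic acid | C[C@]12CCC[C@](C)(C(=O)O)[C@@H]1CC[C@@H](CO[Si](c3ccccc3)(c3ccccc3)C(C)(C)C)[C@@H]2CCC1=CCOC1=O | intermediate
32 | (1S,4aR,5S,6R,8aR)-6-(hydroxymethyl)-1,4a-dimethyl-5-[2-(2-oxo-2,5-dihydrofuran-3-yl)ethyl]decahydronaphthalene-1-carboxylic acid | C[C@]12CCC[C@](C)(C(=O)O)[C@@H]1CC[C@@H](CO)[C@@H]2CCC1=CCOC1=O | target

**Step count and risks**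

Total step count: 18. Longest linear sequence: 16 steps (steps 1, 2, 4–14, 16–18).

Most likely to fail, step 12: the inside methyl group on the diene terminus may slow the cycloaddition so much that Lewis-acid-induced oligomerisation of the diene or erosion of endo selectivity takes over. The fallback drops the Lewis acid and changes the dienophile. It sets out from 19: Wittig reaction with tert-butyl (triphenylphosphoranylidene)acetate should give the tert-butyl trienoate F1. Heating F1 in toluene with BHT at about 170 °C in a sealed tube (the reversible 1,5-hydrogen shift of the diene only stores material) should give the trans-fused tert-butyl ester F2, to be separated from any cis-fused isomer. Deprotonation with LiN(iPr)2 in THF at −78 °C and addition of MeI should give the 4α-methyl ester F3 by the same α-face approach as in step 13. Acidolysis with CF3CO2H in CH2Cl2 then returns to the route at 25.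

Second, step 5: enantio- or syn/anti-selection may be insufficient, or the bromoborane may attack the silyl ether or the silylalkyne during the long reaction time. The fallback gives up asymmetric induction for a resolution and sets out from 9. LiN(iPr)2 in THF/DMPU at −78 °C followed by TBSCl should give the silyl ketene acetal F4, which on warming rearranges to the racemic silyl ester F5 and on aqueous work-up gives the racemic syn acid F6. Treatment with (R)-1-phenylethylamine gives two diastereomeric salts, the salt of 12 F7 and the salt of its enantiomer F8, which are separated by fractional crystallisation. Acidification of F7 with aqueous HCl returns to the route at 12.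

Third, step 16: slow transmetalation of the hindered alkylborane may allow protodeboronation or β-hydride elimination, or the base may degrade the bromobutenolide. The fallback builds the same side chain by olefination and sets out from 25. Hydroboration with 9-BBN-H and oxidation with NaOH/H2O2 should give the primary alcohol F9, and Dess–Martin oxidation the aldehyde F10. Wittig reaction with 3-(triphenylphosphoranylidene)dihydrofuran-2(3H)-one (a bought lactone ring, used in excess because of the free acid) should give the (E)-alkylidene lactone F11. Hydrogenation with H2 and RhCl(PPh3)3 should saturate the ring-A alkene to give the alkylidene lactone F12. Heating F12 with RhCl3·3H2O in EtOH should move the exocyclic double bond into the ring and returns to the route at 31.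

**Further compounds**

F1 | step 12 | tert-butyl (2E,6R,7S,8E)-6-{[(tert-butyldiphenylsilyl)oxy]methyl}-7-ethenyl-8-methylundeca-2,8,10-trienoate | CC(C)(C)OC(=O)/C=C/CC[C@@H](CO[Si](c1ccccc1)(c1ccccc1)C(C)(C)C)[C@H](C=C)/C(C)=C/C=C
F2 | step 12 | tert-butyl ester analogue of 22 (trans-fused, 4α-CO2tBu) | C[C@]12C=CC[C@@H](C(=O)OC(C)(C)C)[C@@H]1CC[C@@H](CO[Si](c3ccccc3)(c3ccccc3)C(C)(C)C)[C@@H]2C=C
F3 | step 12 | tert-butyl ester of 25 (4α-methyl, 4β-CO2tBu) | C[C@]12C=CC[C@](C)(C(=O)OC(C)(C)C)[C@@H]1CC[C@@H](CO[Si](c3ccccc3)(c3ccccc3)C(C)(C)C)[C@@H]2C=C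
F4 | step 5 | tert-butyldimethylsilyl ketene acetal of 9 (alkyl chain cis to O–Si) | CC(C)(C)[Si](C)(C)OCCC/C=C(/OC/C=C/C#C[Si](C)(C)C)O[Si](C)(C)C(C)(C)C
F5 | step 5 | racemic syn tert-butyldimethylsilyl ester of F6 | CC(C)(C)[Si](C)(C)OCCC[C@@H](C(=O)O[Si](C)(C)C(C)(C)C)[C@H](C=C)C#C[Si](C)(C)C.CC(C)(C)[Si](C)(C)OCCC[C@H](C(=O)O[Si](C)(C)C(C)(C)C)[C@@H](C=C)C#C[Si](C)(C)C
F6 | step 5 | racemic syn acid (12 and its enantiomer) | CC(C)(C)[Si](C)(C)OCCC[C@@H](C(=O)O)[C@H](C=C)C#C[Si](C)(C)C.CC(C)(C)[Si](C)(C)OCCC[C@H](C(=O)O)[C@@H](C=C)C#C[Si](C)(C)C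
F7 | step 5 | (R)-1-phenylethylammonium salt of 12 | C[C@@H]([NH3+])c1ccccc1.CC(C)(C)[Si](C)(C)OCCC[C@@H](C([O-])=O)[C@H](C=C)C#C[Si](C)(C)C
F8 | step 5 | (R)-1-phenylethylammonium salt of the enantiomer of 12 | C[C@@H]([NH3+])c1ccccc1.CC(C)(C)[Si](C)(C)OCCC[C@H](C([O-])=O)[C@@H](C=C)C#C[Si](C)(C)C
F9 | step 16 | primary alcohol from 25 (C12–OH) | C[C@]12C=CC[C@](C)(C(=O)O)[C@@H]1CC[C@@H](CO[Si](c3ccccc3)(c3ccccc3)C(C)(C)C)[C@@H]2CCO
F10 | step 16 | aldehyde from F9 (C12 aldehyde) | C[C@]12C=CC[C@](C)(C(=O)O)[C@@H]1CC[C@@H](CO[Si](c3ccccc3)(c3ccccc3)C(C)(C)C)[C@@H]2CC=O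
F11 | step 16 | (E)-alkylidene lactone (C12=C13 exocyclic, ring-A alkene present) | C[C@]12C=CC[C@](C)(C(=O)O)[C@@H]1CC[C@@H](CO[Si](c3ccccc3)(c3ccccc3)C(C)(C)C)[C@@H]2C/C=C1\CCOC1=O
F12 | step 16 | (E)-alkylidene lactone with saturated ring A | C[C@]12CCC[C@](C)(C(=O)O)[C@@H]1CC[C@@H](CO[Si](c3ccccc3)(c3ccccc3)C(C)(C)C)[C@@H]2C/C=C1\CCOC1=O
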